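The runs were generated by integration on assumed constants; noise was put on by code.

A one-step world counts one Z per X, and this flask is charged at 1.05 Z per X. But J is a tris adduct that takes 3 Z per X, so at this ratio, lower than that, Z is the limiting reagent for J, and the Z ratio is the setting we follow.

the same everywhere: Z 10.5 mM

| flask | X | G | remark | time |
|---|---|---|---|---|
| Monday's | 5 mM | 3 mM | run made earlier |  |
| Thursday's | 20 mM | 3 mM | run made earlier |  |
| Saturday's | 10 mM | 4.5 mM | run made earlier |  |
| flask | 10 mM | 3.00 mM |  | 2.5 h |

| run | time / h | J / % | X / % |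
|---|---|---|---|
| Monday's | 0.250 | 0.2 | 83.4 |
| Monday's | 0.833 | 3.9 | 41.3 |
| Monday's | 1.33 | 9.6 | 25.1 |
| Monday's | 2.00 | 16.0 | 16.7 |
| Monday's | 3.00 | 22.6 | 11.5 |
| Thursday's | 0.250 | 0.3 | 86.9 |
| Thursday's | 0.833 | 0.8 | 63.6 |
| Thursday's | 1.33 | 0.9 | 61.6 |
| Thursday's | 2.00 | 0.5 | 61.6 |
| Thursday's | 3.00 | 0.8 | 61.4 |
| Saturday's | 0.250 | 0 | 84.5 |
| Saturday's | 0.417 | 0.2 | 72.1 |
| Saturday's | 0.833 | 1.7 | 48.5 |
| Saturday's | 1.50 | 4.3 | 39.4 |
| Saturday's | 3.00 | 4.6 | 36.3 |

(readings scatter by 0.3 percentage points)

- as a solid, counted per litre of solution: Z
- at the start none of Z is in solution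
- the reaction counts as stopped when no species that holds the X changes by six tenths of a point or more over the second half of the time

- at 2.5 h, what has stopped the reaction, if anything has (for what has run out or reacted, a solid counts together with what of it has only dissolved) (forward and back rates have come level / all of X has reacted / it is still moving)
- amount of J at 2.5 h, in percent of the X charged

Monday's run, at a ratio of 2.10, reads J 22.6% at 3.00 h. Thursday's, at 0.525, reads 0.8%. Both ran at the flask's G, so we reckon the steepness 2.41, the logarithm of the ratio of the two J readings over the logarithm of the ratio of the two Z ratios. Carried to the flask's ratio from Thursday, it gives our first number, J 4.25%, which belongs to 3.00 h rather than the asked 2.5 h and rests on a small reading good to 0.3 percentage points.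

The second way uses a different run. Saturday's has the flask's ratio but more G, and reads J 4.3% at 1.50 h and 4.6% at 3.00 h. The first way has the right G and the second the right ratio, and they differ by 0.35 points, about the scatter of one reading, so we trust a J near these two. Saturday's X still fell 3.1 points over that last stretch, against the 0.6 points that count as stopped, and from that reading we expect the flask to be still moving.

The forecast says it is still moving, as we do, but puts J at 7.5%, with a range of 5% to 10.5%, “between Saturday's 0.46 mM and Monday's roughly 1 mM”. That is higher than both our numbers.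

The flask's answer is that it is still moving, with J 4.76%, so the forecast holds within its tolerance, though J lies below its low end. X goes from 41.5% at 1.25 h to 36.9% at 2.50 h, with solid Z at 0% of its charge.

    X + Q → L (k = 3.50 M⁻¹ min⁻¹)
    Q + E → J (k = 1.23 M⁻¹ min⁻¹)
    L + G → D (k = 0.273 M⁻¹ min⁻¹)
    Z ⇌ Q, rate k4*(cs4 - [Q]) while solid is left; crystals form when [Q] > cs4 (solubility = 7.10 mM, k = 0.104 min⁻¹)
    Q + L → E (k = 5.96 M⁻¹ min⁻¹)

The neighbouring flask with 6.0 mM of X has a ratio of 1.75, and the steepness carried from our first number gives 14.6%, again for the later time of the readings behind it. That neighbour holds J 14.6% at 2.50 h.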